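**Strategy**

The synthesis is built on opening the pyranone (ring C) at C4a–C4, C4–C3 and O1–C2. In ring C, C2 sits between the ring oxygen O1 and the exocyclic aryloxy oxygen, with C3–H and the C4 ketone beside it; this O1–C2(OAr)=C3–C4(=O) array is exactly what an aryl ynol ether, carbon monoxide and an o-iodophenol deliver. A single palladium-catalysed carbonylative Stille coupling with in-situ 6-endo oxa-Michael closure therefore unites both prenylated arenes and forms ring C. The precursors are a phloroglucinol-derived 2-iodo-6-prenylphenol bearing two MOM ethers (ring A) and the tributylstannyl ynol ether of a MOM-protected 2-prenylhydroquinone (ring B).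

Key step: step 11

Remark: the target has no stereocentre and its prenyl double bonds cannot show E/Z isomerism, so no step has to control configuration; the only defined double-bond geometry on the way (E in compound 17) is lost again in step 10.

**Ring A partner**

Step 1
Reactants: 1 phloroglucinol
Product: 2 3,5-bis(methoxymethoxy)phenol
Conditions: MOMCl (2.1 equiv), i-Pr2NEt, CH2Cl2–DMF, 0 °C to rt; chromatography
Reagents that add atoms: chloromethyl methyl ether (MOMCl), COCCl
Why: Base-mediated O-alkylation of the phenols with MOMCl on the threefold-symmetric triol should give a statistical mixture from which the bis-ether with one free hydroxyl is separated, the mono-ether being recyclable.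

Step 2
Reactants: 2 3,5-bis(methoxymethoxy)phenol
Product: 3 2-iodo-3,5-bis(methoxymethoxy)phenol
Conditions: BnMe3N·ICl2 (1.0 equiv), NaHCO3, CH2Cl2–MeOH, rt
Reagents that add atoms: benzyltrimethylammonium dichloroiodate, C[N+](C)(C)Cc1ccccc1.Cl[I-]Cl
Why: Electrophilic aromatic iodination directed by the free hydroxyl should go to the carbon ortho to OH, which is less crowded than the carbon between the two MOM ethers, with bicarbonate protecting the acetals and no alkene yet present that could undergo iodoetherification.

Step 3
Reactants: 3 2-iodo-3,5-bis(methoxymethoxy)phenol; 4 3-chloro-3-methylbut-1-yne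
Product: 5 2-iodo-1,5-bis(methoxymethoxy)-3-[(2-methylbut-3-yn-2-yl)oxy]benzene
Conditions: CuCl2·2H2O (1 mol%), DBU, MeCN, 0 °C
Reagents that add atoms: none
Why: Copper-catalysed propargylic etherification (substitution through a copper acetylide/allenylidene) should form the hindered tertiary aryl ether under mild base, with no metal present that inserts into the C–I bond.

Step 4
Reactants: 5 2-iodo-1,5-bis(methoxymethoxy)-3-[(2-methylbut-3-yn-2-yl)oxy]benzene
Product: 6 2-iodo-1,5-bis(methoxymethoxy)-3-[(2-methylbut-3-en-2-yl)oxy]benzene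
Conditions: H2 (1 atm), Pd/CaCO3 poisoned with Pb(OAc)2, quinoline, EtOAc, rt, stopped after one equivalent of H2
Reagents that add atoms: none
Why: Lindlar semi-hydrogenation of the terminal alkyne over the lead- and quinoline-poisoned catalyst should stop at the vinyl group and leave the aryl iodide and the acetals intact.

Step 5
Reactants: 6 2-iodo-1,5-bis(methoxymethoxy)-3-[(2-methylbut-3-en-2-yl)oxy]benzene
Product: 7 2-iodo-3,5-bis(methoxymethoxy)-6-(3-methylbut-2-en-1-yl)phenol
Conditions: PhNEt2, 130 °C
Reagents that add atoms: none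
Why: Aromatic Claisen rearrangement ([3,3]-sigmatropic shift) of the 1,1-dimethylallyl ether should deliver the allyl terminus as a prenyl group to the only unsubstituted ortho carbon, and tautomerisation frees the hydroxyl between the iodine and the new prenyl group.

**Ring B partner**

Step 6
Reactants: 8 4-(tert-butyldimethylsilyloxy)phenol
Product: 9 tert-butyl[4-(methoxymethoxy)phenoxy]dimethylsilane
Conditions: MOMCl, i-Pr2NEt, CH2Cl2, 0 °C to rt
Reagents that add atoms: chloromethyl methyl ether (MOMCl), COCCl
Why: Standard MOM etherification of the single free phenol, which also installs the directing group for the next step.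

Step 7
Reactants: 9 tert-butyl[4-(methoxymethoxy)phenoxy]dimethylsilane; 10 prenyl bromide (1-bromo-3-methylbut-2-ene)
Product: 13 tert-butyl[4-(methoxymethoxy)-3-(3-methylbut-2-en-1-yl)phenoxy]dimethylsilane, via aryllithium 11 (not isolated), via arylcopper 12 (not isolated)
Conditions: s-BuLi, TMEDA, THF, −78 °C; CuBr·SMe2, −78 to −40 °C; then 10, −78 to 0 °C
Reagents that add atoms: none
Why: Directed ortho-metalation by the chelating MOM ether (the silyl ether directs poorly), transmetalation to the arylcopper and SN2 allylation with prenyl bromide should place the prenyl group ortho to the MOM-protected oxygen.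

Step 8
Reactants: 13 tert-butyl[4-(methoxymethoxy)-3-(3-methylbut-2-en-1-yl)phenoxy]dimethylsilane
Product: 14 4-(methoxymethoxy)-3-(3-methylbut-2-en-1-yl)phenol
Conditions: Bu4NF, AcOH, THF, 0 °C to rt
Reagents that add atoms: none
Why: Fluoride-mediated cleavage of the aryl silyl ether, buffered with acetic acid, should free the phenol without touching the MOM ether or the alkene.

Step 9
Reactants: 14 4-(methoxymethoxy)-3-(3-methylbut-2-en-1-yl)phenol; 15 trichloroethylene
Product: 17 4-{[(E)-1,2-dichloroethenyl]oxy}-1-(methoxymethoxy)-2-(3-methylbut-2-en-1-yl)benzene, via dichloroacetylene 16 (not isolated)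
Conditions: K2CO3, DMF, 70 °C
Reagents that add atoms: none
Why: Base-induced dehydrochlorination of trichloroethylene gives dichloroacetylene in solution, to which the phenoxide adds with anti protonation (vinylic substitution by elimination–addition), giving the E-dichlorovinyl ether.

Step 10
Reactants: 17 4-{[(E)-1,2-dichloroethenyl]oxy}-1-(methoxymethoxy)-2-(3-methylbut-2-en-1-yl)benzene
Product: 20 tributyl{[4-(methoxymethoxy)-3-(3-methylbut-2-en-1-yl)phenoxy]ethynyl}stannane, via aryloxy chloroalkyne 18 (not isolated), via lithium aryloxyacetylide 19 (not isolated)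
Conditions: n-BuLi (2.2 equiv), THF, −78 to −40 °C; Bu3SnCl, −78 °C to rt; rapid filtration through Et3N-washed silica
Reagents that add atoms: tributyltin chloride, CCCC[Sn](Cl)(CCCC)CCCC
Why: Dehydrochlorination followed by lithium–chlorine exchange should give the lithium aryloxyacetylide, which is stannylated at carbon; an aryl ynol ether has no β-hydrogen for retro-ene loss to a ketene, so it should survive isolation and later heating.

**Union and end game**

Step 11
Reactants: 7 2-iodo-3,5-bis(methoxymethoxy)-6-(3-methylbut-2-en-1-yl)phenol; 20 tributyl{[4-(methoxymethoxy)-3-(3-methylbut-2-en-1-yl)phenoxy]ethynyl}stannane; 21 carbon monoxide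
Product: 23 5,7-bis(methoxymethoxy)-2-[4-(methoxymethoxy)-3-(3-methylbut-2-en-1-yl)phenoxy]-8-(3-methylbut-2-en-1-yl)-4H-chromen-4-one, via aryloxy ynone 22 (not isolated)
Conditions: Pd2(dba)3 (5 mol%), AsPh3 (20 mol%), CO (1 atm), 1,4-dioxane, 60 °C; then i-Pr2NEt (cat.), rt
Reagents that add atoms: none
Why: Proposed new method: oxidative addition of zerovalent palladium into the C–I bond of 7, CO insertion to the aroylpalladium iodide, transfer of the alkynyl group from tin in 20 and reductive elimination should give the push-pull ynone 22, whose free ortho hydroxyl then adds to the aryloxy-bearing alkyne carbon, a trace of hindered amine finishing the closure if needed. The closest known reactions are the palladium-catalysed carbonylative annulation of o-iodophenols with terminal alkynes to chromones and flavones and the carbonylative Stille coupling of aryl iodides with alkynylstannanes, alkoxyalkynylstannanes included, to ynones; an aryloxyalkyne partner has not been shown in either. Ring C closes by 6-endo-dig oxa-Michael addition, forming O1–C2 after the coupling has made C4a–C4 and C4–C3. No stereocentre is formed. The step needs carbonylative instead of direct coupling and 6-endo instead of 5-exo (aurone) closure: the electron-rich, doubly ortho-substituted arylpalladium should take up CO readily under a CO atmosphere, and the aryloxy donor makes the oxygen-bearing β-carbon the electrophilic terminus while the α-carbon is electron-rich, so the phenol goes to C2. Neutral, amine-free Stille conditions spare the ynol ether, and the two MOM ethers leave only the hydroxyl next to the prenyl group free to cyclise, which fixes the 8-prenyl pattern.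

Step 12
Reactants: 23 5,7-bis(methoxymethoxy)-2-[4-(methoxymethoxy)-3-(3-methylbut-2-en-1-yl)phenoxy]-8-(3-methylbut-2-en-1-yl)-4H-chromen-4-one
Product: 24 epimedonin J
Conditions: NaHSO4·SiO2, CH2Cl2, 0 °C to rt
Reagents that add atoms: none
Why: Acid-catalysed hydrolysis of the three aryl MOM acetals by a mild solid proton source in a non-nucleophilic solvent (adsorbed water as the only nucleophile) should free the phenols without protonating the prenyl alkenes and without any species that could add to C2 of the 2-aryloxypyranone.

**Compound list**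

1 | phloroglucinol | Oc1cc(O)cc(O)c1 | starting material
2 | 3,5-bis(methoxymethoxy)phenol | COCOc1cc(O)cc(OCOC)c1 | intermediate
3 | 2-iodo-3,5-bis(methoxymethoxy)phenol | COCOc1cc(O)c(I)c(OCOC)c1 | intermediate
4 | 3-chloro-3-methylbut-1-yne | CC(C)(Cl)C#C | starting material
5 | 2-iodo-1,5-bis(methoxymethoxy)-3-[(2-methylbut-3-yn-2-yl)oxy]benzene | COCOc1cc(OC(C)(C)C#C)c(I)c(OCOC)c1 | intermediate
6 | 2-iodo-1,5-bis(methoxymethoxy)-3-[(2-methylbut-3-en-2-yl)oxy]benzene | COCOc1cc(OC(C)(C)C=C)c(I)c(OCOC)c1 | intermediate
7 | 2-iodo-3,5-bis(methoxymethoxy)-6-(3-methylbut-2-en-1-yl)phenol | COCOc1cc(OCOC)c(CC=C(C)C)c(O)c1I | intermediate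
8 | 4-(tert-butyldimethylsilyloxy)phenol | CC(C)(C)[Si](C)(C)Oc1ccc(O)cc1 | starting material
9 | tert-butyl[4-(methoxymethoxy)phenoxy]dimethylsilane | COCOc1ccc(O[Si](C)(C)C(C)(C)C)cc1 | intermediate
10 | prenyl bromide (1-bromo-3-methylbut-2-ene) | CC(C)=CCBr | starting material
11 | [5-(tert-butyldimethylsilyloxy)-2-(methoxymethoxy)phenyl]lithium | [Li]c1cc(O[Si](C)(C)C(C)(C)C)ccc1OCOC | intermediate
12 | [5-(tert-butyldimethylsilyloxy)-2-(methoxymethoxy)phenyl]copper | [Cu]c1cc(O[Si](C)(C)C(C)(C)C)ccc1OCOC | intermediate
13 | tert-butyl[4-(methoxymethoxy)-3-(3-methylbut-2-en-1-yl)phenoxy]dimethylsilane | COCOc1ccc(O[Si](C)(C)C(C)(C)C)cc1CC=C(C)C | intermediate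
14 | 4-(methoxymethoxy)-3-(3-methylbut-2-en-1-yl)phenol | COCOc1ccc(O)cc1CC=C(C)C | intermediate
15 | trichloroethylene | ClC=C(Cl)Cl | starting material
16 | dichloroacetylene | ClC#CCl | intermediate
17 | 4-{[(E)-1,2-dichloroethenyl]oxy}-1-(methoxymethoxy)-2-(3-methylbut-2-en-1-yl)benzene | COCOc1ccc(O/C(Cl)=C\Cl)cc1CC=C(C)C | intermediate
18 | 4-[(chloroethynyl)oxy]-1-(methoxymethoxy)-2-(3-methylbut-2-en-1-yl)benzene | COCOc1ccc(OC#CCl)cc1CC=C(C)C | intermediate
19 | {[4-(methoxymethoxy)-3-(3-methylbut-2-en-1-yl)phenoxy]ethynyl}lithium | [Li]C#COc1ccc(OCOC)c(CC=C(C)C)c1 | intermediate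
20 | tributyl{[4-(methoxymethoxy)-3-(3-methylbut-2-en-1-yl)phenoxy]ethynyl}stannane | CCCC[Sn](CCCC)(CCCC)C#COc1ccc(OCOC)c(CC=C(C)C)c1 | intermediate
21 | carbon monoxide | [C-]#[O+] | starting material
22 | 1-[2-hydroxy-4,6-bis(methoxymethoxy)-3-(3-methylbut-2-en-1-yl)phenyl]-3-[4-(methoxymethoxy)-3-(3-methylbut-2-en-1-yl)phenoxy]prop-2-yn-1-one | COCOc1cc(OCOC)c(CC=C(C)C)c(O)c1C(=O)C#COc2ccc(OCOC)c(CC=C(C)C)c2 | intermediate
23 | 5,7-bis(methoxymethoxy)-2-[4-(methoxymethoxy)-3-(3-methylbut-2-en-1-yl)phenoxy]-8-(3-methylbut-2-en-1-yl)-4H-chromen-4-one | COCOc1ccc(Oc2cc(=O)c3c(OCOC)cc(OCOC)c(CC=C(C)C)c3o2)cc1CC=C(C)C | intermediate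
24 | epimedonin J, 5,7-dihydroxy-2-[4-hydroxy-3-(3-methylbut-2-en-1-yl)phenoxy]-8-(3-methylbut-2-en-1-yl)-4H-chromen-4-one | CC(C)=CCc1cc(Oc2cc(=O)c3c(O)cc(O)c(CC=C(C)C)c3o2)ccc1O | target

**Step count and risks**

Total steps: 12. Longest linear sequence: 7 steps (steps 1–5, 11, 12, or equally steps 6–10, 11, 12).

Steps most likely to fail:

1. Step 11 (key step). Direct, CO-free coupling could outrun carbonylation. The free phenol could protodestannylate the ynol ether, or the ynol ether could break down on palladium. Ring closure could also take the 5-exo course. The fallback builds the pyranone first and introduces the aryloxy group last by known addition–elimination chemistry. It sets out from 7. Stille coupling with tributyl(1-ethoxyvinyl)stannane (Pd(PPh3)4, toluene, 90 °C) would give the enol ether 2-(1-ethoxyethenyl)-3,5-bis(methoxymethoxy)-6-(3-methylbut-2-en-1-yl)phenol F1. Brief treatment with cold dilute HCl in THF would hydrolyse it to the acetophenone 1-[2-hydroxy-4,6-bis(methoxymethoxy)-3-(3-methylbut-2-en-1-yl)phenyl]ethanone F2. Condensation with CS2 and KOt-Bu in THF would give 4-hydroxy-5,7-bis(methoxymethoxy)-8-(3-methylbut-2-en-1-yl)-2H-chromene-2-thione F3. S-Methylation (MeI, K2CO3, acetone) would give 5,7-bis(methoxymethoxy)-2-(methylthio)-8-(3-methylbut-2-en-1-yl)-4H-chromen-4-one F4. Oxidation with H2O2 and catalytic (NH4)6Mo7O24·4H2O in EtOH, which oxidises sulfides in the presence of trisubstituted alkenes, would give 5,7-bis(methoxymethoxy)-2-(methylsulfonyl)-8-(3-methylbut-2-en-1-yl)-4H-chromen-4-one F5. Displacement of methanesulfinate from C2 by phenol 14 (K2CO3, DMF, rt) would return to the route at 23.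

2. Step 12. Protonation of a prenyl alkene next to a freed phenol could lead to chroman formation, and the C2 aryloxy ketene acetal could be hydrolysed or solvolysed once the pyranone carbonyl is protonated. The fallback avoids free protic acid by exchanging the protecting groups. It sets out from 23. TESOTf and 2,2'-bipyridyl in CH2Cl2 at 0 °C would convert the three aryl MOM ethers into silyl ethers, giving 5,7-bis(triethylsilyloxy)-2-[4-(triethylsilyloxy)-3-(3-methylbut-2-en-1-yl)phenoxy]-8-(3-methylbut-2-en-1-yl)-4H-chromen-4-one F6. Desilylation with HF·pyridine buffered by pyridine in THF at 0 °C would return to the route at 24.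

3. Step 4. Hydrodeiodination or over-reduction of the vinyl group could accompany the semi-hydrogenation, and the tertiary allyl ether formed is prone to ionisation before it rearranges in step 5. The fallback replaces the propargylation, reduction and rearrangement sequence by direct ortho C-alkylation. It sets out from 3. Deprotonation with NaH in toluene would give sodium 2-iodo-3,5-bis(methoxymethoxy)phenoxide F7. Alkylation of this tight ion pair with prenyl bromide 10 in the non-polar solvent at rt should favour the free ortho carbon over oxygen, returning to the route at 7 and bypassing 5 and 6.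

Further compounds
F1 | step 11 | 2-(1-ethoxyethenyl)-3,5-bis(methoxymethoxy)-6-(3-methylbut-2-en-1-yl)phenol | COCOc1cc(OCOC)c(CC=C(C)C)c(O)c1C(=C)OCC
F2 | step 11 | 1-[2-hydroxy-4,6-bis(methoxymethoxy)-3-(3-methylbut-2-en-1-yl)phenyl]ethanone | COCOc1cc(OCOC)c(CC=C(C)C)c(O)c1C(C)=O
F3 | step 11 | 4-hydroxy-5,7-bis(methoxymethoxy)-8-(3-methylbut-2-en-1-yl)-2H-chromene-2-thione | COCOc1cc(OCOC)c(CC=C(C)C)c2oc(=S)cc(O)c12
F4 | step 11 | 5,7-bis(methoxymethoxy)-2-(methylthio)-8-(3-methylbut-2-en-1-yl)-4H-chromen-4-one | COCOc1cc(OCOC)c(CC=C(C)C)c2oc(SC)cc(=O)c12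
F5 | step 11 | 5,7-bis(methoxymethoxy)-2-(methylsulfonyl)-8-(3-methylbut-2-en-1-yl)-4H-chromen-4-one | COCOc1cc(OCOC)c(CC=C(C)C)c2oc(S(C)(=O)=O)cc(=O)c12
F6 | step 12 | 5,7-bis(triethylsilyloxy)-2-[4-(triethylsilyloxy)-3-(3-methylbut-2-en-1-yl)phenoxy]-8-(3-methylbut-2-en-1-yl)-4H-chromen-4-one | CC[Si](CC)(CC)Oc1ccc(Oc2cc(=O)c3c(O[Si](CC)(CC)CC)cc(O[Si](CC)(CC)CC)c(CC=C(C)C)c3o2)cc1CC=C(C)C
F7 | step 4 | sodium 2-iodo-3,5-bis(methoxymethoxy)phenoxide | [Na+].[O-]c1cc(OCOC)cc(OCOC)c1I
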